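The numbers in the tables were computed for an exercise, noise included.

Slowness is the question here: how long may we wait for target before its slow loss overtakes what substrate still feeds it?

| flask | substrate | remark | time |
|---|---|---|---|
| eta | 0.80 M | the very flask that is asked about, followed so far |  |
| alpha | 0.54 M | run made earlier |  |
| flask | 0.80 M |  | 6.0 min |

| run | time / min | target / % | substrate / % |
|---|---|---|---|
| eta | 0.667 | 14.8 | 52.8 |
| eta | 0.833 | 17.2 | 47.5 |
| eta | 1.33 | 19.3 | 34.1 |
| eta | 1.50 | 20.9 | 32.0 |
| eta | 2.50 | 21.6 | 19.3 |
| alpha | 0.667 | 11.8 | 60.0 |
| alpha | 0.833 | 13.0 | 53.5 |
| alpha | 1.33 | 15.0 | 39.5 |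
| alpha | 1.50 | 14.8 | 35.0 |
| alpha | 2.50 | 16.4 | 23.1 |

(readings scatter by 1 percentage point)

- in percentages every species weighs as the substrate in it: one target or over-reaction product counts as two
- in percentages every species weighs as the substrate in it: one idle adduct counts as three
- for target the idle adduct is counted in
- what may be going on: 2 substrate <-> target; substrate <-> dormant form; target -> over-reaction product; substrate + target <-> idle adduct
- in an amount of target, one idle adduct counts as one target

* the moment within 6.0 min at which there is most target
* the amount of target, in percent of the substrate charged, at that time

We count in half-lives. In the eta run, which is the flask asked about, substrate falls from 52.8% to 19.3% between 0.667 min and 2.50 min. That gives 1.26 min as the substrate half-life, the time in which the substrate reading halves over that stretch. The alpha run reads 1.33 min, with a smaller charge.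

Two extreme versions of the flask stand on either side of the peak. Reckoned without any loss, target peaks at the last moment, 6.0 min. Reckoned with a loss faster than the feed, it peaks by the first reading, 0.667 min. But the eta target climbs from 14.8% to 21.6%, though its last step, 0.7 percentage points, lies inside the scatter.

Between them, the feed goes as the square of c(substrate). Each half-life cuts it to a quarter, and after two half-lives it stands at 6.25% of its value where the count began. So we commit to a peak near 2.52 min, a little after the last eta reading.

The forecast says 3 min and 22%, later than our time: “Target then declines slowly.”

The flask gives 2.56 min and 22.6%.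

    2 substrate ⇌ target (K = 2.00 L mol⁻¹, k = 0.00444 L mol⁻¹ s⁻¹)
    substrate ⇌ dormant form (K = 9.13, k = 0.00783 s⁻¹)
    target → over-reaction product (k = 0.00614 s⁻¹)
    substrate + target ⇌ idle adduct, settled at all times (K = 42.0 L mol⁻¹)

Half of the turnover to target up to 6.0 min is done by 0.442 min, and half of the turnover to over-reaction product by 3.90 min. The peak stands between these times, at 2.03 of our half-lives. Carried to the neighbour flask charged with 1.4 M, two of our half-lives stand near 2.52 min, before 6.0 min, so target should end below its peak there. That neighbour flask gives a best of 30.8% and 26.2% at 6.00 min.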